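Divide the plateau of monomer in chains by the square root of the initiator loading, and see what that ratio does across the earlier runs.

| setting | north | north-west | north-east | east | violet | grey |
|---|---|---|---|---|---|---|
| free monomer | 0.25 M (fed, over 80 s) | 0.25 M (fed, over 80 s) | 0.25 M (fed, over 80 s) | 0.14 M (fed, over 80 s) | 0.080 M | 0.25 M (fed, over 80 s) |
| initiator | 2.4 mol% | 3.7 mol% | 8.4 mol% | 2 mol% | 8 mol% | 2 mol% |
| remark | run made earlier | run made earlier | run made earlier | run made earlier | everything together at the start |  |
| time |  |  |  |  | 80 min | 80 min |

- north (time / min: monomer in chains / %, free monomer / %): 4.00: 14, 67; 10.0: 27, 42; 20.0: 34, 21; 30.0: 37, 16; 40.0: 37, 13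
- north-west (time / min: monomer in chains / %, free monomer / %): 4.00: 19, 65; 10.0: 32, 38; 20.0: 43, 21; 30.0: 47, 12; 40.0: 47, 9
- north-east (time / min: monomer in chains / %, free monomer / %): 4.00: 25, 58; 10.0: 44, 28; 20.0: 58, 13; 30.0: 63, 6; 40.0: 61, 2
- east (time / min: monomer in chains / %, free monomer / %): 8.00: 16, 61; 15.0: 27, 42; 25.0: 31, 32; 30.0: 30, 26; 40.0: 35, 23

(standard deviation of a reading: 1.5 percentage points)

- where the amount of free monomer changes, what is given in equivalents or mol% on it follows

- the winner by amount of monomer in chains, in percent of the free monomer charged; "neither" if no more than 2 percentage points parts them (violet / grey / neither)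
- how much monomer in chains is there at the end, in percent of the free monomer charged: violet
- how much monomer in chains is there at the end, in percent of the free monomer charged: grey

Watch north in slow motion. At 4.00 min it holds 14% in chains and 67% free, so 19.0% is in neither form. North-east at that time has 25% in chains and 17.0% in neither. Its chains stand 1.79 times north's, while the root of the loadings gives 1.87, so in these two readings early growth sits close to the root of the loading.

By 20.0 min north has 34% in chains and 21% free, and growth is slowing. At 30.0 min and at 40.0 min its chains read 37%, while its free monomer reads 16% and then 13%.

Average the last two readings of each run and divide. North gives 2.39, north-west 2.44, and east, at 0.14 M, 2.30. Their mean, 2.38, is the reach: the plateau share of chains per square root of loading.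

North-east, at 8.4 mol%, reads lower, at 2.14, so in these readings the reach does not carry over to that loading. My reckoning therefore gives grey 33.6% from the reach, and violet 60.5% from north-east's value. Violet's concentration lies outside the runs, so that is the weaker number.

The forecast names violet, with 50% for violet and 35% for grey, arguing that in violet “the side reaction is three times slower”. On violet it stands below my figure; on the winner we agree.

The flasks give violet: 54.2% for violet and 33.6% for grey.

    free monomer + initiating radical → growing radical + monomer in chains (k = 1.30 × 10⁵ M⁻¹ s⁻¹)
    initiator → 2 initiating radical (k = 0.0760 min⁻¹)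
    2 free monomer → homo dimer (k = 0.170 M⁻¹ min⁻¹)
    free monomer + growing radical → monomer in chains + growing radical, rate k4*[growing radical]*[free monomer] (k = 2.00 × 10⁵ M⁻¹ min⁻¹)
    2 growing radical → dead chain (k = 1.40 × 10⁸ M⁻¹ s⁻¹)
    monomer in chains ⇌ isomer of the product (K = 14.0, k = 0.00290 min⁻¹)

At the asked time grey's ratio comes to 2.37, and violet's to 1.92, lower than north-east's. Grey's chains stop short mainly because of the turning of 2 growing radical into dead chain: with that step taken away, grey goes from 33.6% to 79.6%. Part of the gap between the flasks is the loading: with the difference in loading taken away, violet falls from 54.2% to 30.7%. A neighbouring flask, like grey but with 0.8 mol% of initiator, should hold 21.3% by the reach, and it holds 22.6%.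

The numbers in the tables stem from a simulated flask with constants of no real substance.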